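Against 15 s of reaction stood 6.28 s at −20 °C: this is the relaxation time τ of the pair target and isomer of the product, the reciprocal of forward plus reverse rate constant, in which any departure of the pair from its equilibrium shrinks by a factor e. The flasks share one charge and differ in their temperature.

the same everywhere: starting material 0.10 M; partner 1.50 equiv; second substrate 0.500 equiv; third substrate 1.00 equiv; time 15 s

| charge | temperature | remark |
|---|---|---|
| Tuesday's | −5 °C |  |
| Friday's | −20 °C |  |
| Monday's |  | at −5 °C until 5.0 s, from then on at −20 °C |

    starting material + partner → target (k1 = 0.55 M⁻¹ s⁻¹, Ea1 = 52.0 kJ mol⁻¹)
    second substrate + partner → second product (k2 = 9.2 M⁻¹ s⁻¹, Ea2 = 48.0 kJ mol⁻¹)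
    third substrate + partner → third product (k3 = 0.062 M⁻¹ s⁻¹, Ea3 = 58.0 kJ mol⁻¹)
    target ⇌ isomer of the product (K4 = 1.3, k4 = 0.090 s⁻¹, Ea4 = 58.0 kJ mol⁻¹, ΔH4 = −37.0 kJ mol⁻¹)
    starting material → decomposition product (k5 = 3.1 × 10⁻⁴ s⁻¹, Ea5 = 78.0 kJ mol⁻¹)
    (constants at −20 °C)

- the constants hold at −20 °C; other temperatures follow from the activation energies and enthalpies

* which flask leads in share of target in all that became target or isomer of the product ("all alike" within 1.5 percentage points) (Tuesday's / Friday's / Monday's / all alike)
* share of target in all that became target or isomer of the product, Tuesday's
* share of target in all that became target or isomer of the product, Friday's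
* share of target in all that became target or isomer of the product, Monday's

I treated target and isomer as one pool, fed with fresh target, whose target share φ drifts with time constant τ toward φeq, the reciprocal of one plus K, where K is the equilibrium constant of the isomerisation. At −20 °C, φeq was 43.5%. At −5 °C, K fell to 0.486 and the forward constant grew by 4.7, the factor of the step to the third product, which has the same activation energy. So φeq became 67.3% and τ 0.778 s. Tuesday's flask thus ran 19.3 time constants, and I put it just above φeq.

Friday's flask ran 2.39 time constants, so it needed a bracket. Fresh target has share one, so φ is φeq plus M times what φeq lacks of one, M being the decay factor averaged over the ages in the pool. Had the pool formed at the start, φ would be 48.7%, the bound from below. A steady feed gives younger material and 65.0%, the bound from above.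

Then I went round again. In Friday's flask the second substrate reacts faster than the starting material and takes its partner early, which leaves partner and starting material about equal. Taking them as equal, I let starting material fall as its charge over one plus k·c·t, with k the rate constant of the step to target and c the charge. The feed at the end is therefore 0.300 of its opening value, a decay rate λ of 0.0802 s⁻¹. Averaging with that feed gave M of 0.302 and φ of 60.6%.

For Monday's flask, cold relaxation over the last 10.0 s from 67.3% gave 48.3%, a bound from below, since later target is younger. I ranked Tuesday's first, above Friday's.

The forecast said Tuesday's, with 67.7%, 59.8% and 52%, holding that on Friday's “isomerisation lags equilibrium”. Its Friday's value lay inside my bracket, 0.80 percentage points below my figure. The simulation gave Tuesday's, with 67.6%, 59.8% and 51.9%, so the forecast was right.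

The reverse step, isomer of the product to target, is the main reason for Tuesday's share: struck out, that share fell from 67.6% to 4.46%. Friday's flask at 15 s was still under kinetic control, its share placed by the time allowed together with that reverse step, and a tenfold time took it to 43.6%, close to φeq. A reading of Friday's at 40 s spans 6.37 time constants, with the feed down to 0.0977 of its opening value. The same average gives 46.9%, and that reading stood at 46.8%.

Its constants are invented; the run is a simulation.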